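**Plan**

1. Numbering: C1 is the ring-fusion carbon with the methyl, C2/C3 the CH2 groups of five-membered ring A, C4 the isopropyl carbinol, C5 the ring-fusion CH, then round seven-membered ring B C6 (aroyloxy), C7 (CH2), C8 (methyl carbinol), C9 (CHOH), C10 (CH2); β is the face of the C1 methyl, α the other face.
2. Retrosynthetic cuts, in order: the C6–O aroyl bond; the C4–isopropyl bond (back to a C4 ketone); H–C5 and HO–C6 (back to C5=C6); the C8–O and C9–O bonds (back to C8=C9, itself from a C9 ketone); last the ring B bonds C1–C10 and C7–C8.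
3. Enabling feature: ring B is a three-carbon piece C8–C9–C10 with oxygen on its middle carbon C9, joined at both ends to the four-carbon piece C7–C6–C5–C1 that ends at quaternary C1. This is the pattern of a 2-oxyallyl cation added to a 1,3-diene, here the vinylcyclopentene C1=C5–C6=C7 built on ring A.
4. Forward order: ring A comes from a bromocyclopentenone (reduction, silylation, vinylation); ring B is closed by the (4+3) cycloaddition; then C9=O to C8=C9 to the cis-diol, C5=C6 to C5–H/C6–OH, C4–O to ketone to isopropyl carbinol, and the aroyl ester last.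
5. Stereochemistry: a CBS reduction sets C4; its β-silyloxy group sends the oxyallyl cation (C1) and the borane (C5, C6) to the α face; the β C1 methyl then sends osmium (C8, C9) and the isopropyl nucleophile (C4) to the α face.

Key step: step 4

Remark on the chemistry: ketone 8 is expected as a mixture of C8 epimers (the 8β-methyl epimer is drawn); this is assumed harmless because C8 becomes sp2 in step 5.

**Route**

Step 1
Reactants: 1 2-bromo-3-methylcyclopent-2-en-1-one
Product: 2 (S)-2-bromo-3-methylcyclopent-2-en-1-ol
Conditions: (R)-2-methyl-CBS-oxazaborolidine (10 mol %), BH3·SMe2, THF, −20 °C; then MeOH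
Reagents that add atoms: none
Why: Corey–Bakshi–Shibata reduction, in which the α-bromovinyl arm acts as the large group, so the (R)-catalyst should deliver hydride to the face that gives the (S)-carbinol.

Step 2
Reactants: 2 (S)-2-bromo-3-methylcyclopent-2-en-1-ol
Product: 3 (S)-[(2-bromo-3-methylcyclopent-2-en-1-yl)oxy](tert-butyl)dimethylsilane
Conditions: TBSCl, imidazole, DMF, rt
Reagents that add atoms: tert-butyldimethylsilyl chloride, CC(C)(C)[Si](C)(C)Cl
Why: Imidazole-promoted silylation of a secondary allylic alcohol, which installs the bulky group that later shields the β face and does not touch the stereocentre.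

Step 3
Reactants: 3 (S)-[(2-bromo-3-methylcyclopent-2-en-1-yl)oxy](tert-butyl)dimethylsilane; 4 vinylboronic acid pinacol ester
Product: 5 (S)-tert-butyldimethyl[(3-methyl-2-vinylcyclopent-2-en-1-yl)oxy]silane
Conditions: Pd(dppf)Cl2 (5 mol %), K2CO3, 1,4-dioxane/H2O, 80 °C
Reagents that add atoms: none
Why: Suzuki–Miyaura coupling of a cyclic vinyl bromide with a vinylboronate, which builds the diene C1=C5–C6=C7 under basic conditions that leave the allylic silyl ether and its stereocentre intact.

Step 4
Reactants: 5 (S)-tert-butyldimethyl[(3-methyl-2-vinylcyclopent-2-en-1-yl)oxy]silane; 6 3-chlorobutan-2-one (racemic)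
Product: 8 ring B ketone (1R,4S; 4β-OTBS; 1β-methyl; C9=O; C5=C6; 8-methyl as epimer mixture), via 1-methyl-2-oxidoallyl cation 7 (not isolated)
Conditions: LiClO4 (3 M in Et2O), Et3N (3 equiv), slow addition of 6 (3 equiv), rt
Reagents that add atoms: none
Why: Et3N enolises 6 toward its methyl group and lithium-assisted loss of chloride gives 7, a two-electron three-carbon partner that adds across the four-electron s-cis diene of 5 in a concerted but asynchronous (or rapid stepwise) (4+3) cycloaddition. The closest known reaction type is the (4+3) cycloaddition of oxyallyl cations from α-halo ketones and base with open-chain and semicyclic 1,3-dienes. Ring B is closed in the (4+3) cycloaddition mode by the bonds C7–C8 and C1–C10, leaving C5=C6 at the ring fusion. The quaternary centre C1 is controlled by the C4 stereocentre, since the cation should add to the diene face anti to the bulky silyloxy group so that C10 enters α and the methyl ends β (1R); C8 is not controlled and need not be. The step needs one orientation of the unsymmetrical cation: the leading bond should join the open, most nucleophilic diene terminus C7 to the methyl-bearing terminus that carries more positive charge, and the lagging bond then joins the unsubstituted CH2 terminus to C1, whereas the reverse orientation would have to join two crowded carbons. The ring-locked C1=C5 and the freely rotating vinyl group make the s-cis geometry easy to reach, and three alkyl substituents make the diene electron-rich enough for the electrophile.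

Step 5
Reactants: 8 ring B ketone
Product: 9 C8=C9 enol triflate (1R,4S; 9-OTf; C5=C6 retained)
Conditions: Tf2O, 2,6-di-tert-butyl-4-methylpyridine, CH2Cl2, 0 °C to rt
Reagents that add atoms: trifluoromethanesulfonic anhydride, O=S(=O)(OS(=O)(=O)C(F)(F)F)C(F)(F)F
Why: Enol triflate formation under equilibrating conditions (O-sulfonylation, then proton loss) should give the more substituted C8=C9 enol because the C10 side is neopentyl, and both C8 epimers converge on the same product.

Step 6
Reactants: 9 C8=C9 enol triflate
Product: 10 diene (1R,4S; C8=C9 trisubstituted with the C8 methyl; C5=C6)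
Conditions: Pd(OAc)2 (5 mol %), PPh3, Bu3N, HCO2H, DMF, 60 °C
Reagents that add atoms: none
Why: Palladium-catalysed formate reduction of a vinyl triflate (oxidative addition, formate exchange, decarboxylation, C–H reductive elimination), which replaces OTf by H without moving the double bond.

Step 7
Reactants: 10 diene
Product: 11 8α,9α-diol (1R,4S,8R,9S; C5=C6 retained)
Conditions: K2OsO4·2H2O (2 mol %), NMO, acetone/H2O, 0 °C
Reagents that add atoms: N-methylmorpholine N-oxide, C[N+]1([O-])CCOCC1; water, O
Why: Upjohn dihydroxylation, a syn addition that should take the open C8=C9 alkene before C5=C6 (flanked by quaternary C1 and the silyloxy carbon C4) and approach anti to the pseudo-axial C1 methyl, setting C8 (R) and C9 (S) together.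

Step 8
Reactants: 11 8α,9α-diol
Product: 12 8α,9α-acetonide (1R,4S,8R,9S)
Conditions: 2,2-dimethoxypropane, PPTS (cat.), CH2Cl2, rt
Reagents that add atoms: 2,2-dimethoxypropane, COC(C)(C)OC
Why: Acid-catalysed transketalisation onto a cis-1,2-diol, mild enough to leave the silyl ether, so that only the C6 hydroxyl made next is free.

Step 9
Reactants: 12 8α,9α-acetonide
Product: 14 6α-alcohol (1R,4S,5S,6S,8R,9S; 5α-H), via C6 alkylborane 13 (not isolated)
Conditions: BH3·THF, THF, 0 °C to rt; then NaOH, H2O2, 0 °C
Reagents that add atoms: hydrogen peroxide, OO; borane–tetrahydrofuran, [BH3-][O+]1CCCC1 (its boron stays only in 13)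
Why: Brown hydroboration–oxidation, in which BH3 should add syn with boron on the less substituted C6 and on the α face, away from both the C1 methyl and the C4 silyloxy group, so that oxidation with retention gives 5α-H and 6α-OH (5S,6S) and the trans ring fusion.

Step 10
Reactants: 14 6α-alcohol
Product: 15 6α-benzyl ether (1R,4S,5S,6S,8R,9S)
Conditions: 2-benzyloxy-1-methylpyridinium triflate, MgO, PhCF3, 85 °C
Reagents that add atoms: 2-benzyloxy-1-methylpyridinium triflate, C[n+]1ccccc1OCc1ccccc1.[O-]S(=O)(=O)C(F)(F)F
Why: O-Benzylation by thermal benzyl transfer from a neutral pyridinium salt, which avoids an alkoxide (and thus silyl migration from O4 to O6) and gives an ether that is neither a leaving group nor a Grignard target in steps 12 and 13.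

Step 11
Reactants: 15 6α-benzyl ether
Product: 16 4β-alcohol (1R,4S,5R,6S,8R,9S; the C5 descriptor changes by priority only)
Conditions: TBAF, THF, rt to 40 °C
Reagents that add atoms: none
Why: Fluoride cleavage of the silyl ether, to which the benzyl ether and the acetonide are inert.

Step 12
Reactants: 16 4β-alcohol
Product: 17 C4 ketone (1R,5S,6S,8R,9S)
Conditions: Dess–Martin periodinane, NaHCO3, CH2Cl2, 0 °C to rt
Reagents that add atoms: none
Why: Dess–Martin oxidation under buffered, non-basic conditions, chosen so that the C5 hydrogen α to the new ketone is not epimerised and the β-benzyloxy group is not eliminated.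

Step 13
Reactants: 17 C4 ketone
Product: 18 4β-hydroxy-4α-isopropyl tertiary alcohol (1R,4R,5S,6S,8R,9S)
Conditions: iPrMgCl, anhydrous CeCl3, THF, −78 °C; then aq. NH4Cl
Reagents that add atoms: isopropylmagnesium chloride, CC(C)[Mg]Cl
Why: CeCl3-mediated Grignard (organocerium) 1,2-addition, whose weakly basic nucleophile should add without enolising or reducing the hindered ketone and attack the α face, anti to the C1 methyl that screens the β face of the five-membered ring, so the hydroxyl ends β (4R).

Step 14
Reactants: 18 4β-hydroxy-4α-isopropyl tertiary alcohol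
Product: 19 4β,6α-diol (1R,4R,5S,6S,8R,9S; acetonide retained)
Conditions: H2 (1 atm), Pd(OH)2/C, EtOAc/MeOH, rt
Reagents that add atoms: none
Why: Catalytic hydrogenolysis of the benzyl ether, which frees the C6 hydroxyl in a molecule that has no other reducible group.

Step 15
Reactants: 19 4β,6α-diol; 20 4-(benzyloxy)benzoyl chloride
Product: 21 6α-[4-(benzyloxy)benzoate] (1R,4R,5S,6S,8R,9S)
Conditions: DMAP, Et3N, CH2Cl2, rt to 40 °C
Reagents that add atoms: none
Why: DMAP-catalysed acylation by an acid chloride, which should take only the secondary C6 hydroxyl because the C4 hydroxyl is tertiary and the diol is masked.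

Step 16
Reactants: 21 6α-[4-(benzyloxy)benzoate]
Product: 23 target CNP0197754.3, via phenol acetonide 22 (not isolated)
Conditions: H2 (1 atm), Pd/C, MeOH, rt; then 1 M aq. HCl, rt
Reagents that add atoms: none
Why: Hydrogenolysis of the aryl benzyl ether followed in the same flask by acid-catalysed hydrolysis of the isopropylidene acetal, conditions under which the hindered secondary aroyl ester and the tertiary alcohols should survive.

**Compound list**

1 | 2-bromo-3-methylcyclopent-2-en-1-one | CC1=C(Br)C(=O)CC1 | starting material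
2 | (S)-2-bromo-3-methylcyclopent-2-en-1-ol | O[C@H]1CCC(C)=C1Br | intermediate
3 | (S)-[(2-bromo-3-methylcyclopent-2-en-1-yl)oxy](tert-butyl)dimethylsilane | CC(C)(C)[Si](C)(C)O[C@H]1CCC(C)=C1Br | intermediate
4 | vinylboronic acid pinacol ester (4,4,5,5-tetramethyl-2-vinyl-1,3,2-dioxaborolane) | C=CB1OC(C)(C)C(C)(C)O1 | starting material
5 | (S)-tert-butyldimethyl[(3-methyl-2-vinylcyclopent-2-en-1-yl)oxy]silane; diene C1=C5–C6=C7 with 4β-OTBS | CC(C)(C)[Si](C)(C)O[C@H]1CCC(C)=C1C=C | intermediate
6 | 3-chlorobutan-2-one (racemic) | CC(Cl)C(C)=O | starting material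
7 | 1-methyl-2-oxidoallyl cation (lithium-paired oxyallyl cation; not isolated) | C[CH+]C([O-])=C | intermediate
8 | ring B ketone: (1R,4S)-4β-(tert-butyldimethylsilyloxy)-1β,8-dimethyl hydroazulene with C9=O and C5=C6 (plan numbering; 8β-methyl epimer drawn) | CC(C)(C)[Si](C)(C)O[C@H]1CC[C@]2(C)CC(=O)[C@@H](C)CC=C21 | intermediate
9 | C8=C9 enol triflate of 8: (1R,4S), 9-trifluoromethanesulfonyloxy, C5=C6 | CC(C)(C)[Si](C)(C)O[C@H]1CC[C@]2(C)CC(OS(=O)(=O)C(F)(F)F)=C(C)CC=C21 | intermediate
10 | diene: (1R,4S)-4β-OTBS-1β,8-dimethyl hydroazulene with C5=C6 and C8=C9 | CC(C)(C)[Si](C)(C)O[C@H]1CC[C@]2(C)CC=C(C)CC=C21 | intermediate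
11 | 8α,9α-diol: (1R,4S,8R,9S), 4β-OTBS, C5=C6 | CC(C)(C)[Si](C)(C)O[C@H]1CC[C@]2(C)C[C@H](O)[C@](C)(O)CC=C21 | intermediate
12 | 8α,9α-acetonide of 11: (1R,4S,8R,9S) | CC(C)(C)[Si](C)(C)O[C@H]1CC[C@]2(C)C[C@@H]3OC(C)(C)O[C@]3(C)CC=C21 | intermediate
13 | C6 alkylborane: 6α-BH2, 5α-H, 4β-OTBS, 8α,9α-acetonide (not isolated) | CC(C)(C)[Si](C)(C)O[C@H]1CC[C@]2(C)C[C@@H]3OC(C)(C)O[C@]3(C)C[C@H](B)[C@H]21 | intermediate
14 | 6α-alcohol: (1R,4S,5S,6S,8R,9S), 5α-H, 4β-OTBS, 8α,9α-acetonide | CC(C)(C)[Si](C)(C)O[C@H]1CC[C@]2(C)C[C@@H]3OC(C)(C)O[C@]3(C)C[C@H](O)[C@H]21 | intermediate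
15 | 6α-benzyl ether of 14: (1R,4S,5S,6S,8R,9S) | CC(C)(C)[Si](C)(C)O[C@H]1CC[C@]2(C)C[C@@H]3OC(C)(C)O[C@]3(C)C[C@H](OCc4ccccc4)[C@H]21 | intermediate
16 | 4β-alcohol: (1R,4S,5R,6S,8R,9S), 6α-OBn, 8α,9α-acetonide | O[C@H]1CC[C@]2(C)C[C@@H]3OC(C)(C)O[C@]3(C)C[C@H](OCc4ccccc4)[C@H]21 | intermediate
17 | C4 ketone: (1R,5S,6S,8R,9S), 6α-OBn, 8α,9α-acetonide | O=C1CC[C@]2(C)C[C@@H]3OC(C)(C)O[C@]3(C)C[C@H](OCc4ccccc4)[C@H]21 | intermediate
18 | 4β-hydroxy-4α-isopropyl tertiary alcohol: (1R,4R,5S,6S,8R,9S), 6α-OBn, 8α,9α-acetonide | CC(C)[C@]1(O)CC[C@]2(C)C[C@@H]3OC(C)(C)O[C@]3(C)C[C@H](OCc4ccccc4)[C@H]21 | intermediate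
19 | 4β,6α-diol: (1R,4R,5S,6S,8R,9S), 8α,9α-acetonide | CC(C)[C@]1(O)CC[C@]2(C)C[C@@H]3OC(C)(C)O[C@]3(C)C[C@H](O)[C@H]21 | intermediate
20 | 4-(benzyloxy)benzoyl chloride | O=C(Cl)c1ccc(OCc2ccccc2)cc1 | starting material
21 | 6α-[4-(benzyloxy)benzoate] of 19: (1R,4R,5S,6S,8R,9S) | CC(C)[C@]1(O)CC[C@]2(C)C[C@@H]3OC(C)(C)O[C@]3(C)C[C@H](OC(=O)c4ccc(OCc5ccccc5)cc4)[C@H]21 | intermediate
22 | phenol acetonide: 6α-(4-hydroxybenzoate), 8α,9α-acetonide (not isolated) | CC(C)[C@]1(O)CC[C@]2(C)C[C@@H]3OC(C)(C)O[C@]3(C)C[C@H](OC(=O)c4ccc(O)cc4)[C@H]21 | intermediate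
23 | CNP0197754.3: (3R,3aS,4S,6R,7S,8aR)-3,6,7-trihydroxy-6,8a-dimethyl-3-(propan-2-yl)decahydroazulen-4-yl 4-hydroxybenzoate (plan numbering 1R,4R,5S,6S,8R,9S) | CC(C)[C@]1(O)CC[C@]2(C)C[C@H](O)[C@](C)(O)C[C@H](OC(=O)c3ccc(O)cc3)[C@H]21 | target

**Step count and risks**

Total step count: 16. Longest linear sequence: 16 steps (1 to 23); compounds 4, 6 and 20 are bought.

Steps most likely to fail:

1. Step 4. The oxyallyl cation may add with its termini reversed (methyl-bearing carbon next to quaternary C1), may stop after the first C–C bond and lose a proton, or may be consumed before the hindered diene reacts; shielding of the β face by the silyloxy group may also be incomplete. The fallback sets out from diene 5 and removes the orientation question by using a symmetric three-carbon partner. Fe2(CO)9-mediated (4+3) cycloaddition with 1,1,3,3-tetrabromoacetone (benzene, 60 °C) should give the 8,10-dibromo C9 ketone F1. Zn/Cu couple with NH4Cl in MeOH would remove both bromines to give the C9 ketone without the C8 methyl F2. Kinetic enolisation with LDA at −78 °C, which should avoid the neopentyl C10, followed by MeI then installs the C8 methyl, and the route is rejoined at ketone 8.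

2. Step 13. The secondary Grignard reagent may enolise the ketone (epimerising C5 or expelling the C6 benzyloxy group) or reduce it by β-hydride transfer instead of adding, and attack on the α face may be slowed by the neighbouring C6 substituent. The fallback sets out from ketone 17 and uses an sp2 nucleophile that cannot donate a β-hydride. Isopropenylmagnesium bromide with CeCl3 (THF, −78 °C) should give the 4β-hydroxy-4α-isopropenyl compound F3. Hydrogenation over Pd(OH)2/C then saturates the isopropenyl group and removes the benzyl ether in one operation, so the route is rejoined at diol 19 and step 14 is not needed.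

3. Step 7. Osmylation may take place on the β face, on both faces, or in part at C5=C6, and a wrong diol cannot be corrected later. The fallback sets out from diene 10 and uses the Woodward cis-hydroxylation, which places the diol on the face opposite to the one the electrophile prefers; it is therefore the answer if the β face proves the more open one. I2 and AgOAc in AcOH should give the 9β-iodo-8α-acetoxy compound F4. In wet AcOH the acetate displaces iodide from the α face and the acetoxonium ion is hydrolysed to the 8α,9α hydroxy acetate F5 (drawn as the C9 acetate). K2CO3 in MeOH then removes the acetyl group, and the route is rejoined at diol 11.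

**Further compounds**

F1 | step 4 | 8,10-dibromo C9 ketone (4β-OTBS; 1β-methyl; C5=C6; bromine-bearing centres as a mixture) | CC(C)(C)[Si](C)(C)O[C@H]1CC[C@]2(C)C(Br)C(=O)C(Br)CC=C21
F2 | step 4 | C9 ketone without the C8 methyl (4β-OTBS; 1β-methyl; C5=C6) | CC(C)(C)[Si](C)(C)O[C@H]1CC[C@]2(C)CC(=O)CCC=C21
F3 | step 13 | 4β-hydroxy-4α-isopropenyl compound (6α-OBn; 8α,9α-acetonide) | C=C(C)[C@]1(O)CC[C@]2(C)C[C@@H]3OC(C)(C)O[C@]3(C)C[C@H](OCc4ccccc4)[C@H]21
F4 | step 7 | 9β-iodo-8α-acetoxy compound (4β-OTBS; C5=C6) | CC(C)(C)[Si](C)(C)O[C@H]1CC[C@]2(C)C[C@@H](I)[C@](C)(OC(C)=O)CC=C21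
F5 | step 7 | 8α-hydroxy-9α-acetoxy compound (4β-OTBS; C5=C6) | CC(C)(C)[Si](C)(C)O[C@H]1CC[C@]2(C)C[C@H](OC(C)=O)[C@](C)(O)CC=C21
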